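**Retrosynthetic overview**

- Numbering: ring C5–C10; C10 is quaternary (vinyl C1=C2, C14H2O); C8–O; C7 carries C11(=C13)–C12 of the lactone; C6–O; C5 carries C4(=C3H2)–C15.
- The route rests on the homoallylic alcohol unit C6(OH)–C5–C4(=C3H2) in the cyclohexane C5–C10, with C6–O and the C5 propenyl group trans-diequatorial. This is the retron of an allylsilane adding to a C6 aldehyde to form C5–C6.
- Rings: cyclohexane first (step 15, the only ring-forming C–C bond), then the γ-lactone O6→C12 (step 16).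
- Acyclic precursor: C10 from a copper-catalysed SN2′ coupling of an alkenylboronate (from propargyl alcohol by Duboudin carbomagnesiation) with a trisubstituted allylic phosphate; C7/C8 from a syn-aldol of a tert-butyl succinyl thiazolidinethione.
- End game: α-methylenation, desilylation and diacetylation, PMB removal, oxidation of C15 to the enal.

Key step: step 15

Assumption: the antipode of the chiral NHC ligand in step 9 is taken to be the one that delivers the alkenyl group to the Si face of C10 in 16, which gives (R)-C10; if the first antipode tried delivers to the Re face, the other is used.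

**Route**

Step 1
Reactants: 1 prop-2-yn-1-ol; 2 (trimethylsilyl)methylmagnesium chloride
Product: 4 (2E)-3-iodo-2-[(trimethylsilyl)methyl]prop-2-en-1-ol (iodine cis to CH2OH), via alkenylmagnesium alkoxide 3 (not isolated)
Conditions: 2 (2.5 equiv), CuI (10 mol%), Et2O/THF, 0 °C → rt; then I2, −78 → 0 °C; aq. NH4Cl
Reagents that add atoms: iodine, II
Why: Copper-catalysed anti-carbomagnesiation of the propargylic alkoxide (Duboudin reaction) puts the silylmethyl group on the internal carbon and magnesium on the terminal carbon, held cis to CH2O in a five-membered chelate, and iodinolysis with retention then fixes iodine cis to CH2OH, the geometry needed at C5=C4.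

Step 2
Reactants: 4 (2E)-3-iodo-2-[(trimethylsilyl)methyl]prop-2-en-1-ol
Product: 5 4-methoxybenzyl ether of 4
Conditions: NaH, PMBCl, Bu4NI (cat.), THF/DMF, 0 °C → rt
Reagents that add atoms: 4-methoxybenzyl chloride, COc1ccc(CCl)cc1
Why: Williamson etherification of the sodium alkoxide keeps the medium basic, so the acid-labile 2-substituted allylsilane and the alkenyl iodide are untouched.

Step 3
Reactants: 5 4-methoxybenzyl ether of 4
Product: 7 alkenyl pinacol boronate (boron cis to CH2OPMB), via alkenyllithium 6 (not isolated)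
Conditions: t-BuLi (2.1 equiv), Et2O, −78 °C; then i-PrOBpin, −78 °C → rt; H2O
Reagents that add atoms: 2-isopropoxy-4,4,5,5-tetramethyl-1,3,2-dioxaborolane, CC(C)OB1OC(C)(C)C(C)(C)O1
Why: Iodine–lithium exchange on the alkenyl iodide proceeds with retention of geometry at −78 °C and the alkenyllithium is trapped at boron by the isopropoxyboronate (borylation of an organolithium).

Step 4
Reactants: 8 4,4-diethoxybut-1-yne
Product: 10 5,5-diethoxypent-2-yn-1-ol, via lithium acetylide 9 (not isolated)
Conditions: n-BuLi, THF, −78 °C; then (CH2O)n, −78 °C → rt; H2O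
Reagents that add atoms: formaldehyde (as paraformaldehyde), C=O
Why: Deprotonation of the terminal alkyne and addition of the acetylide to formaldehyde is a standard propargylic alcohol synthesis, and the acetal is inert to base.

Step 5
Reactants: 10 5,5-diethoxypent-2-yn-1-ol
Product: 12 (2Z)-5,5-diethoxy-3-iodopent-2-en-1-ol, via cyclic alkenylalanate 11 (not isolated)
Conditions: Red-Al, THF, 0 °C → rt; then I2, THF, −78 °C; aq. Rochelle salt/Na2S2O3/NaHCO3
Reagents that add atoms: iodine, II
Why: Hydroxyl-directed trans-hydroalumination with Red-Al delivers hydride to C2 and aluminium to C3 within a cyclic alkenylalanate, and iodinolysis with retention gives the (Z)-3-iodo allylic alcohol with iodine on the future C10.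

Step 6
Reactants: 13 (tributylstannyl)methanol
Product: 14 tert-butyldimethyl[(tributylstannyl)methoxy]silane
Conditions: TBSCl, imidazole, DMF, rt
Reagents that add atoms: tert-butyldimethylsilyl chloride, CC(C)(C)[Si](C)(C)Cl
Why: Silylation of a primary alcohol with TBSCl/imidazole is routine and gives the tin reagent that carries C14 with its final protecting group.

Step 7
Reactants: 12 (2Z)-5,5-diethoxy-3-iodopent-2-en-1-ol; 14 tert-butyldimethyl[(tributylstannyl)methoxy]silane
Product: 15 (2Z)-3-(TBS-oxymethyl)-5,5-diethoxypent-2-en-1-ol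
Conditions: Pd(PPh3)4 (5 mol%), CuI (10 mol%), DMF, 60 °C
Reagents that add atoms: none
Why: Stille (Kosugi–Migita) cross-coupling transfers the α-silyloxymethyl group from tin in preference to butyl and proceeds with retention at the alkenyl iodide, so CH2OTBS ends cis to CH2OH.

Step 8
Reactants: 15 (2Z)-3-(TBS-oxymethyl)-5,5-diethoxypent-2-en-1-ol
Product: 16 diethyl allylic phosphate of 15
Conditions: (EtO)2P(O)Cl, pyridine, DMAP (cat.), CH2Cl2, 0 °C
Reagents that add atoms: diethyl chlorophosphate, CCOP(=O)(Cl)OCC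
Why: O-Phosphorylation of the primary allylic alcohol with a chlorophosphate under nucleophilic catalysis installs the leaving group for copper-catalysed allylic substitution without touching the acetal.

Step 9
Reactants: 7 alkenyl pinacol boronate; 16 diethyl allylic phosphate
Product: 17 (R)-1,4-diene acetal with quaternary C10 (vinyl, CH2OTBS, CH2CH(OEt)2, alkenylsilane)
Conditions: CuCl (5 mol%), chiral sulfonate-bearing imidazolinium salt (NHC precursor, 5.5 mol%), NaOMe (1.5 equiv), THF, 22 → 50 °C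
Reagents that add atoms: none
Why: Copper-catalysed enantioselective allylic substitution with an alkenylboronate: methoxide-promoted boron-to-copper transmetalation gives an NHC–alkenylcopper that adds SN2′, anti to the phosphate, at the disubstituted alkene terminus, creating the quaternary C10 and the vinyl group, and the chiral sulfonate-bridged NHC selects the Si face of C10 and so sets (R)-C10.

Step 10
Reactants: 17 (R)-1,4-diene acetal
Product: 18 (3R,4E)-aldehyde (C8 aldehyde, C10 quaternary)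
Conditions: PPTS (0.2 equiv), acetone/H2O (10:1), 40 °C
Reagents that add atoms: water, O
Why: Acid-catalysed acetal hydrolysis with a pyridinium salt is mild enough for the allylsilane and the silyl ether, and the aldehyde formed has a quaternary β-carbon and no α-stereocentre to lose.

Step 11
Reactants: 19 4-tert-butoxy-4-oxobutanoic acid; 20 (4R)-4-benzyl-1,3-thiazolidine-2-thione
Product: 21 tert-butyl 4-[(4R)-4-benzyl-2-thioxo-1,3-thiazolidin-3-yl]-4-oxobutanoate
Conditions: DCC, DMAP (cat.), CH2Cl2, 0 °C → rt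
Reagents that add atoms: none
Why: Carbodiimide-mediated N-acylation (Steglich conditions) of the thiazolidinethione by the free acid of the half-ester is the standard route to such activated imides.

Step 12
Reactants: 21 N-succinyl thiazolidinethione; 18 (3R,4E)-aldehyde
Product: 23 syn-aldol adduct (7R,8S,10R), via chlorotitanium Z-enolate 22 (not isolated)
Conditions: TiCl4 (1.05 equiv), i-Pr2NEt (1.1 equiv), NMP (1.0 equiv), CH2Cl2, 0 °C; then 18, −78 → 0 °C; aq. NH4Cl
Reagents that add atoms: none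
Why: Crimmins titanium-mediated aldol: the chlorotitanium Z-enolate reacts through the non-chelated Zimmerman–Traxler chair ("Evans-syn" mode, amine plus NMP) with the (R)-benzyl group shielding one enolate face, so that C7 (R) and C8 (S) are set syn by reagent control irrespective of the remote C10 centre, while the tert-butyl ester resists attack by the C8 titanium alkoxide.

Step 13
Reactants: 23 syn-aldol adduct
Product: 24 C8 TBS ether of 23
Conditions: TBSOTf, 2,6-lutidine, CH2Cl2, −78 → 0 °C
Reagents that add atoms: tert-butyldimethylsilyl trifluoromethanesulfonate, CC(C)(C)[Si](C)(C)OS(=O)(=O)C(F)(F)F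
Why: Silylation of the hindered secondary aldol hydroxyl with the silyl triflate and a hindered pyridine is fast at low temperature and blocks retro-aldol cleavage and lactonisation.

Step 14
Reactants: 24 C8 TBS ether
Product: 25 acyclic allylsilane aldehyde (C6 aldehyde; 7R,8S,10R)
Conditions: i-Bu2AlH (1.5 equiv), CH2Cl2, −78 °C; aq. Rochelle salt
Reagents that add atoms: none
Why: The thiazolidinethione imide is reduced by DIBAL-H at −78 °C through a stable tetrahedral aluminium adduct that collapses to the aldehyde only on work-up, releasing the auxiliary and leaving the tert-butyl ester and the C7 configuration intact.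

Step 15
Reactants: 25 acyclic allylsilane aldehyde
Product: 26 cyclohexanol (5S,6R,7S,8S,10R) with the C5 2-(PMB-oxymethyl)vinyl group
Conditions: Me2AlCl (2.5 equiv), CH2Cl2, −78 → −40 °C; aq. NaHCO3/Rochelle salt
Reagents that add atoms: none
Why: Me2AlCl binds the C6 aldehyde and the γ-carbon C5 of the 2-substituted allylsilane adds to it (intramolecular Hosomi–Sakurai reaction, the silicon-directed counterpart of the type I carbonyl-ene closure of citronellal to isopulegol), giving a β-silyl-stabilised cation at C4 that loses the silyl group to chloride and leaves the C4=C3 methylene regiospecifically. The cyclohexane closes 6-exo-trig at the carbonyl carbon, with the nucleophilic alkene exocyclic to the new ring, through a chair. C6 is set by the aluminium-bound oxygen taking the equatorial site trans to the equatorial C7 acetate arm, and C5 by the propenyl group taking the equatorial site trans to that oxygen. The chair is fixed by the existing centres: the C7 and C8 substituents are equatorial and, at (R)-C10, vinyl is equatorial and CH2OTBS axial, whereas the ring-flipped alternative would put three groups axial. The step needs trans,trans selectivity across C5/C6/C7 and retention of the C7 configuration; the geometry of the silane (CH2SiMe3 trans to C10) lets the C–Si bond align anti to the forming bond without clashing with the C10 substituents, and the proton-scavenging methylaluminium reagent at −78 °C suppresses protodesilylation, α-epimerisation and β-elimination of the silyloxy group.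

Step 16
Reactants: 26 cyclohexanol
Product: 27 trans-fused γ-lactone (O6–C12)
Conditions: t-BuOK (0.2 equiv), THF, 0 °C → rt
Reagents that add atoms: none
Why: Base-catalysed intramolecular transesterification (lactonisation): the equatorial C6 alkoxide attacks the ester of the adjacent equatorial C7 acetate arm 5-exo-trig and expels tert-butoxide, which carries the chain, giving the trans-fused γ-lactone without disturbing any stereocentre.

Step 17
Reactants: 27 trans-fused γ-lactone
Product: 29 α-(dimethylaminomethyl) lactone (C11 epimers), via lactone lithium enolate 28 (not isolated)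
Conditions: LDA, THF, −78 °C; then CH2=NMe2+ I−, −78 °C → rt
Reagents that add atoms: N,N-dimethylmethyleneiminium iodide (Eschenmoser's salt), C=[N+](C)C.[I-]
Why: The lactone lithium enolate at C11 undergoes a Mannich reaction with Eschenmoser's salt; no β-leaving group is present and the configuration of the new C11 centre is irrelevant because it is removed in the next step.

Step 18
Reactants: 29 α-(dimethylaminomethyl) lactone
Product: 31 α-methylene γ-lactone (bis-TBS, PMB), via trimethylammonium iodide 30 (not isolated)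
Conditions: MeI, MeOH, rt; then aq. NaHCO3, CH2Cl2, rt
Reagents that add atoms: none
Why: Exhaustive N-methylation to the quaternary ammonium salt followed by mild base-induced Hofmann-type (E1cB) elimination gives the α-methylene γ-lactone.

Step 19
Reactants: 31 α-methylene γ-lactone
Product: 32 C8,C14-diol
Conditions: HF·pyridine, pyridine, THF, 0 °C → rt
Reagents that add atoms: none
Why: Acidic fluoride cleaves both silyl ethers without adding to the methylene lactone, and O8 cannot reach C12 in the chair, so the 6,12-lactone is not at risk of translactonisation.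

Step 20
Reactants: 32 C8,C14-diol
Product: 33 C8,C14-diacetate
Conditions: Ac2O, pyridine, DMAP (cat.), CH2Cl2, 0 °C → rt
Reagents that add atoms: acetic anhydride, CC(=O)OC(C)=O
Why: DMAP-catalysed acetylation esterifies the secondary C8 and neopentyl C14 hydroxyls under conditions that leave the methylene lactone untouched.

Step 21
Reactants: 33 C8,C14-diacetate
Product: 34 C15 allylic alcohol
Conditions: DDQ, CH2Cl2/pH 7 buffer (10:1), 0 °C
Reagents that add atoms: none
Why: Oxidative cleavage of the p-methoxybenzyl ether with DDQ (single-electron oxidation of the electron-rich arene and hydrolysis of the oxocarbenium ion) is selective in the presence of acetates, the lactone and unactivated alkenes.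

Step 22
Reactants: 34 C15 allylic alcohol
Product: 35 CNP0200597.1
Conditions: Dess–Martin periodinane, NaHCO3, CH2Cl2, 0 °C → rt
Reagents that add atoms: none
Why: Dess–Martin oxidation of the primary allylic alcohol under buffered neutral conditions gives the 2-substituted propenal without migration of the double bond or epimerisation of C5.

**Compound list**

1 | prop-2-yn-1-ol (propargyl alcohol) | C#CCO | starting material
2 | (trimethylsilyl)methylmagnesium chloride | C[Si](C)(C)C[Mg]Cl | starting material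
3 | chloromagnesium alkoxide of (1E)-3-hydroxy-2-[(trimethylsilyl)methyl]prop-1-enylmagnesium chloride (Mg cis to CH2O) | Cl[Mg]/C=C(/C[Si](C)(C)C)CO[Mg]Cl | intermediate (not isolated)
4 | (2E)-3-iodo-2-[(trimethylsilyl)methyl]prop-2-en-1-ol (iodine cis to CH2OH) | I/C=C(/C[Si](C)(C)C)CO | intermediate
5 | 1-({[(2E)-3-iodo-2-[(trimethylsilyl)methyl]prop-2-en-1-yl]oxy}methyl)-4-methoxybenzene | I/C=C(/C[Si](C)(C)C)COCc1ccc(OC)cc1 | intermediate
6 | (1E)-3-[(4-methoxybenzyl)oxy]-2-[(trimethylsilyl)methyl]prop-1-enyllithium | [Li]/C=C(/C[Si](C)(C)C)COCc1ccc(OC)cc1 | intermediate (not isolated)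
7 | 2-{(1E)-3-[(4-methoxybenzyl)oxy]-2-[(trimethylsilyl)methyl]prop-1-en-1-yl}-4,4,5,5-tetramethyl-1,3,2-dioxaborolane (boron cis to CH2OPMB) | CC1(C)OB(/C=C(/C[Si](C)(C)C)COCc2ccc(OC)cc2)OC1(C)C | intermediate
8 | 4,4-diethoxybut-1-yne | C#CCC(OCC)OCC | starting material
9 | (4,4-diethoxybut-1-yn-1-yl)lithium | [Li]C#CCC(OCC)OCC | intermediate (not isolated)
10 | 5,5-diethoxypent-2-yn-1-ol | OCC#CCC(OCC)OCC | intermediate
11 | sodium bis(2-methoxyethoxy) cyclic alkenylalanate of 10 (2,5-dihydro-1,2-oxaluminole ate complex) | [Na+].COCCO[Al-]1(OCCOC)OCC=C1CC(OCC)OCC | intermediate (not isolated)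
12 | (2Z)-5,5-diethoxy-3-iodopent-2-en-1-ol | OC/C=C(\I)CC(OCC)OCC | intermediate
13 | (tributylstannyl)methanol | CCCC[Sn](CCCC)(CCCC)CO | starting material
14 | tert-butyldimethyl[(tributylstannyl)methoxy]silane | CCCC[Sn](CCCC)(CCCC)CO[Si](C)(C)C(C)(C)C | intermediate
15 | (2Z)-3-({[tert-butyl(dimethyl)silyl]oxy}methyl)-5,5-diethoxypent-2-en-1-ol | OC/C=C(\CO[Si](C)(C)C(C)(C)C)CC(OCC)OCC | intermediate
16 | (2Z)-3-({[tert-butyl(dimethyl)silyl]oxy}methyl)-5,5-diethoxypent-2-en-1-yl diethyl phosphate | CCOP(=O)(OCC)OC/C=C(\CO[Si](C)(C)C(C)(C)C)CC(OCC)OCC | intermediate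
17 | tert-butyl{[(2R,3E)-2-(2,2-diethoxyethyl)-2-ethenyl-5-[(4-methoxybenzyl)oxy]-4-[(trimethylsilyl)methyl]pent-3-en-1-yl]oxy}dimethylsilane | C=C[C@](CO[Si](C)(C)C(C)(C)C)(CC(OCC)OCC)/C=C(\COCc1ccc(OC)cc1)C[Si](C)(C)C | intermediate
18 | (3R,4E)-3-({[tert-butyl(dimethyl)silyl]oxy}methyl)-3-ethenyl-6-[(4-methoxybenzyl)oxy]-5-[(trimethylsilyl)methyl]hex-4-enal | C=C[C@](CO[Si](C)(C)C(C)(C)C)(CC=O)/C=C(\COCc1ccc(OC)cc1)C[Si](C)(C)C | intermediate
19 | 4-tert-butoxy-4-oxobutanoic acid (mono-tert-butyl succinate) | CC(C)(C)OC(=O)CCC(=O)O | starting material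
20 | (4R)-4-benzyl-1,3-thiazolidine-2-thione | S=C1N[C@H](Cc2ccccc2)CS1 | starting material
21 | tert-butyl 4-[(4R)-4-benzyl-2-thioxo-1,3-thiazolidin-3-yl]-4-oxobutanoate | CC(C)(C)OC(=O)CCC(=O)N1C(=S)SC[C@H]1Cc2ccccc2 | intermediate
22 | trichlorotitanium (Z)-enolate of 21 | Cl[Ti](Cl)(Cl)O/C(=C\CC(=O)OC(C)(C)C)N1C(=S)SC[C@H]1Cc2ccccc2 | intermediate (not isolated)
23 | tert-butyl (3R,4S,6R,7E)-3-{[(4R)-4-benzyl-2-thioxo-1,3-thiazolidin-3-yl]carbonyl}-6-({[tert-butyl(dimethyl)silyl]oxy}methyl)-6-ethenyl-4-hydroxy-9-[(4-methoxybenzyl)oxy]-8-[(trimethylsilyl)methyl]non-7-enoate | C=C[C@](CO[Si](C)(C)C(C)(C)C)(C[C@H](O)[C@@H](CC(=O)OC(C)(C)C)C(=O)N1C(=S)SC[C@H]1Cc2ccccc2)/C=C(\COCc3ccc(OC)cc3)C[Si](C)(C)C | intermediate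
24 | tert-butyl (3R,4S,6R,7E)-3-{[(4R)-4-benzyl-2-thioxo-1,3-thiazolidin-3-yl]carbonyl}-4-{[tert-butyl(dimethyl)silyl]oxy}-6-({[tert-butyl(dimethyl)silyl]oxy}methyl)-6-ethenyl-9-[(4-methoxybenzyl)oxy]-8-[(trimethylsilyl)methyl]non-7-enoate | C=C[C@](CO[Si](C)(C)C(C)(C)C)(C[C@H](O[Si](C)(C)C(C)(C)C)[C@@H](CC(=O)OC(C)(C)C)C(=O)N1C(=S)SC[C@H]1Cc2ccccc2)/C=C(\COCc3ccc(OC)cc3)C[Si](C)(C)C | intermediate
25 | tert-butyl (3R,4S,6R,7E)-4-{[tert-butyl(dimethyl)silyl]oxy}-6-({[tert-butyl(dimethyl)silyl]oxy}methyl)-6-ethenyl-3-formyl-9-[(4-methoxybenzyl)oxy]-8-[(trimethylsilyl)methyl]non-7-enoate | C=C[C@](CO[Si](C)(C)C(C)(C)C)(C[C@H](O[Si](C)(C)C(C)(C)C)[C@@H](CC(=O)OC(C)(C)C)C=O)/C=C(\COCc1ccc(OC)cc1)C[Si](C)(C)C | intermediate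
26 | tert-butyl [(1S,2R,3S,4R,6S)-6-{[tert-butyl(dimethyl)silyl]oxy}-4-({[tert-butyl(dimethyl)silyl]oxy}methyl)-4-ethenyl-2-hydroxy-3-{3-[(4-methoxybenzyl)oxy]prop-1-en-2-yl}cyclohexyl]acetate | C=C[C@]1(CO[Si](C)(C)C(C)(C)C)C[C@H](O[Si](C)(C)C(C)(C)C)[C@@H](CC(=O)OC(C)(C)C)[C@H](O)[C@H]1C(=C)COCc2ccc(OC)cc2 | intermediate
27 | (3aS,4S,6R,7S,7aR)-4-{[tert-butyl(dimethyl)silyl]oxy}-6-({[tert-butyl(dimethyl)silyl]oxy}methyl)-6-ethenyl-7-{3-[(4-methoxybenzyl)oxy]prop-1-en-2-yl}hexahydro-1-benzofuran-2(3H)-one | C=C[C@]1(CO[Si](C)(C)C(C)(C)C)C[C@H](O[Si](C)(C)C(C)(C)C)[C@H]2CC(=O)O[C@@H]2[C@H]1C(=C)COCc3ccc(OC)cc3 | intermediate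
28 | lithium enolate of 27 (C11=C12–OLi) | C=C[C@]1(CO[Si](C)(C)C(C)(C)C)C[C@H](O[Si](C)(C)C(C)(C)C)[C@H]2C=C(O[Li])O[C@@H]2[C@H]1C(=C)COCc3ccc(OC)cc3 | intermediate (not isolated)
29 | 3-[(dimethylamino)methyl] derivative of 27 (C3 epimers; otherwise 3aS,4S,6R,7S,7aR) | C=C[C@]1(CO[Si](C)(C)C(C)(C)C)C[C@H](O[Si](C)(C)C(C)(C)C)[C@H]2C(CN(C)C)C(=O)O[C@@H]2[C@H]1C(=C)COCc3ccc(OC)cc3 | intermediate
30 | N,N,N-trimethylammoniomethyl lactone iodide from 29 | C=C[C@]1(CO[Si](C)(C)C(C)(C)C)C[C@H](O[Si](C)(C)C(C)(C)C)[C@H]2C(C[N+](C)(C)C)C(=O)O[C@@H]2[C@H]1C(=C)COCc3ccc(OC)cc3.[I-] | intermediate (not isolated)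
31 | (3aS,4S,6R,7S,7aR)-4-{[tert-butyl(dimethyl)silyl]oxy}-6-({[tert-butyl(dimethyl)silyl]oxy}methyl)-6-ethenyl-7-{3-[(4-methoxybenzyl)oxy]prop-1-en-2-yl}-3-methylidenehexahydro-1-benzofuran-2(3H)-one | C=C[C@]1(CO[Si](C)(C)C(C)(C)C)C[C@H](O[Si](C)(C)C(C)(C)C)[C@H]2C(=C)C(=O)O[C@@H]2[C@H]1C(=C)COCc3ccc(OC)cc3 | intermediate
32 | (3aR,4S,6R,7S,7aR)-6-ethenyl-4-hydroxy-6-(hydroxymethyl)-7-{3-[(4-methoxybenzyl)oxy]prop-1-en-2-yl}-3-methylidenehexahydro-1-benzofuran-2(3H)-one | C=C[C@]1(CO)C[C@H](O)[C@H]2C(=C)C(=O)O[C@@H]2[C@H]1C(=C)COCc3ccc(OC)cc3 | intermediate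
33 | [(3aR,4S,6R,7S,7aR)-4-(acetyloxy)-6-ethenyl-7-{3-[(4-methoxybenzyl)oxy]prop-1-en-2-yl}-3-methylidene-2-oxooctahydro-1-benzofuran-6-yl]methyl acetate | C=C[C@]1(COC(C)=O)C[C@H](OC(C)=O)[C@H]2C(=C)C(=O)O[C@@H]2[C@H]1C(=C)COCc3ccc(OC)cc3 | intermediate
34 | [(3aR,4S,6R,7S,7aR)-4-(acetyloxy)-6-ethenyl-7-(3-hydroxyprop-1-en-2-yl)-3-methylidene-2-oxooctahydro-1-benzofuran-6-yl]methyl acetate | C=C[C@]1(COC(C)=O)C[C@H](OC(C)=O)[C@H]2C(=C)C(=O)O[C@@H]2[C@H]1C(=C)CO | intermediate
35 | [(3aR,4S,6R,7R,7aR)-4-(acetyloxy)-6-ethenyl-3-methylidene-2-oxo-7-(3-oxoprop-1-en-2-yl)octahydro-1-benzofuran-6-yl]methyl acetate (CNP0200597.1) | C=C[C@]1(COC(C)=O)C[C@H](OC(C)=O)[C@H]2C(=C)C(=O)O[C@@H]2[C@H]1C(=C)C=O | target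

**Step count**

Total: 22 steps. Longest linear sequence: 17 steps, from 8 to 35 (steps 4, 5, 7, 8, 9, 10 and 12–22).

**Steps most likely to fail**

1. Step 15. The ring may close through the chair in which the aluminium-bound oxygen is axial, so that C6 is formed with the wrong configuration; protodesilylation of the allylsilane is the competing drain. Fallback (sets out from 25, comes back at 26): the closure is accepted as it comes and C6 is corrected by substitution instead of by the transition state. The C6-epimeric cyclohexanol F1 is subjected to a Mitsunobu reaction (PPh3, DIAD, 4-nitrobenzoic acid, toluene, 0 °C → rt), in which the activated axial hydroxyl is displaced from the equatorial side with inversion to give the equatorial 4-nitrobenzoate F2. Methanolysis (K2CO3, MeOH, 0 °C) should then give 26.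

2. Step 9. The copper catalyst may discriminate poorly between the faces of an alkene whose two C10 substituents (CH2OTBS and CH2CH(OEt)2) are similar in size, or the hindered alkenylcopper may substitute directly (SN2) instead of SN2′. Fallback (sets out from 7, comes back at 23): C10 is made by a sigmatropic route and resolved through the auxiliary.
 - Boronate 7 is joined by Suzuki–Miyaura coupling (Pd(PPh3)4, aq. K3PO4, THF, 40 °C) to (2Z)-4-{[tert-butyl(dimethyl)silyl]oxy}-3-iodobut-2-en-1-ol F3, itself made from commercial 4-{[tert-butyl(dimethyl)silyl]oxy}but-2-yn-1-ol with Red-Al then I2. This gives the dienol F4.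
 - Iridium-catalysed vinyl transfer from vinyl acetate ([Ir(cod)Cl]2, Na2CO3, toluene, 100 °C) gives the allyl vinyl ether F5.
 - Thermal Claisen rearrangement of F5 (toluene, 140 °C) forms C9–C10 and the vinyl group and gives the racemic aldehyde F6.
 - The aldol of step 12 on F6 should give 23 together with its C10 epimer F7; the two diastereomers are separated by chromatography and the route resumes from 23.

3. Step 12. The titanium Lewis acid may trigger side reactions of the allylsilane or the p-methoxybenzyl ether, or the titanium aldolate may close onto the ester. Fallback (sets out from 19 and 18, comes back at 25): a boron-mediated Evans aldol with an oxazolidinone.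
 - Acid 19 is coupled (PivCl, Et3N, THF; then LiCl) with (4R)-4-benzyl-1,3-oxazolidin-2-one to give the imide F8.
 - Its dibutylboron Z-enolate (Bu2BOTf, i-Pr2NEt, CH2Cl2, −78 → 0 °C) adds to 18 to give the syn adduct F9.
 - TBSOTf/2,6-lutidine gives the silyl ether F10.
 - LiBH4 (THF/MeOH, 0 °C) removes the auxiliary reductively, sparing the tert-butyl ester, to give the primary alcohol F11.
 - Dess–Martin oxidation returns to 25.

**Further compounds**

F1 | step 15 | tert-butyl [(1S,2S,3S,4R,6S)-6-{[tert-butyl(dimethyl)silyl]oxy}-4-({[tert-butyl(dimethyl)silyl]oxy}methyl)-4-ethenyl-2-hydroxy-3-{3-[(4-methoxybenzyl)oxy]prop-1-en-2-yl}cyclohexyl]acetate (C6 epimer of 26, axial hydroxyl) | C=C[C@]1(CO[Si](C)(C)C(C)(C)C)C[C@H](O[Si](C)(C)C(C)(C)C)[C@@H](CC(=O)OC(C)(C)C)[C@@H](O)[C@H]1C(=C)COCc2ccc(OC)cc2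
F2 | step 15 | 4-nitrobenzoate of 26 (equatorial C6 ester) | C=C[C@]1(CO[Si](C)(C)C(C)(C)C)C[C@H](O[Si](C)(C)C(C)(C)C)[C@@H](CC(=O)OC(C)(C)C)[C@H](OC(=O)c2ccc(cc2)[N+](=O)[O-])[C@H]1C(=C)COCc3ccc(OC)cc3
F3 | step 9 | (2Z)-4-{[tert-butyl(dimethyl)silyl]oxy}-3-iodobut-2-en-1-ol | OC/C=C(\I)CO[Si](C)(C)C(C)(C)C
F4 | step 9 | (2E,4E)-3-({[tert-butyl(dimethyl)silyl]oxy}methyl)-6-[(4-methoxybenzyl)oxy]-5-[(trimethylsilyl)methyl]hexa-2,4-dien-1-ol | OC/C=C(\C=C(/COCc1ccc(OC)cc1)C[Si](C)(C)C)CO[Si](C)(C)C(C)(C)C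
F5 | step 9 | ethenyl ether of F4 | C=COC/C=C(\C=C(/COCc1ccc(OC)cc1)C[Si](C)(C)C)CO[Si](C)(C)C(C)(C)C
F6 | step 9 | racemic (4E)-3-({[tert-butyl(dimethyl)silyl]oxy}methyl)-3-ethenyl-6-[(4-methoxybenzyl)oxy]-5-[(trimethylsilyl)methyl]hex-4-enal (racemate of 18) | C=CC(CO[Si](C)(C)C(C)(C)C)(CC=O)/C=C(\COCc1ccc(OC)cc1)C[Si](C)(C)C
F7 | step 9 | C10 epimer of 23 (7R,8S,10S) | C=C[C@@](CO[Si](C)(C)C(C)(C)C)(C[C@H](O)[C@@H](CC(=O)OC(C)(C)C)C(=O)N1C(=S)SC[C@H]1Cc2ccccc2)/C=C(\COCc3ccc(OC)cc3)C[Si](C)(C)C
F8 | step 12 | tert-butyl 4-[(4R)-4-benzyl-2-oxo-1,3-oxazolidin-3-yl]-4-oxobutanoate | CC(C)(C)OC(=O)CCC(=O)N1C(=O)OC[C@H]1Cc2ccccc2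
F9 | step 12 | oxazolidinone syn-aldol adduct (7R,8S,10R; oxazolidinone analogue of 23) | C=C[C@](CO[Si](C)(C)C(C)(C)C)(C[C@H](O)[C@@H](CC(=O)OC(C)(C)C)C(=O)N1C(=O)OC[C@H]1Cc2ccccc2)/C=C(\COCc3ccc(OC)cc3)C[Si](C)(C)C
F10 | step 12 | C8 TBS ether of F9 | C=C[C@](CO[Si](C)(C)C(C)(C)C)(C[C@H](O[Si](C)(C)C(C)(C)C)[C@@H](CC(=O)OC(C)(C)C)C(=O)N1C(=O)OC[C@H]1Cc2ccccc2)/C=C(\COCc3ccc(OC)cc3)C[Si](C)(C)C
F11 | step 12 | C6 primary alcohol corresponding to 25 (hydroxymethyl in place of formyl) | C=C[C@](CO[Si](C)(C)C(C)(C)C)(C[C@H](O[Si](C)(C)C(C)(C)C)[C@@H](CC(=O)OC(C)(C)C)CO)/C=C(\COCc1ccc(OC)cc1)C[Si](C)(C)C
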